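A charge of 0.0570 mM of acid on 19 mM of substrate looks too small to carry a run, and your hunch was that the weak acid formed along the way takes over and speeds the flask up. Here is the quick number you asked for.

substrate 19 mM; acid 0.0570 mM; scavenger 1.00 equiv; time 30 min

- part of the substrate that has reacted at 30 min
- pH of the solution at 30 min

- acid is the free proton; pH is minus the decimal logarithm of its molar concentration
- percent here means substrate units held: one homo dimer or idle adduct B counts as two
- what is said of product includes idle adduct B
- what is said of weak acid includes idle adduct A
- for a step with 2 of a species take k times the square, and two of it per event
- in an amount of product, one idle adduct B counts as one product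
- what has gone from substrate into another species counts as reacted, even if it can come back
- run time (flask): 30 min

    substrate + acid → weak acid + acid + product (k1 = 1600 M⁻¹ min⁻¹)
    weak acid ⇌ conjugate base + acid, settled at all times (K2 = 6.3 × 10⁻⁷ M)
    substrate → weak acid + product (k3 = 1.3 × 10⁻⁴ min⁻¹)
    2 substrate → homo dimer (k4 = 1.6 M⁻¹ min⁻¹)
    substrate + weak acid ⇌ idle adduct A, settled at all times (K5 = 19 M⁻¹)
    weak acid + scavenger → scavenged by-product (k6 = 210 M⁻¹ min⁻¹)
    substrate + product ⇌ idle adduct B, settled at all times (K7 = 28 M⁻¹)

1. The catalysed step hands back its acid at each turn, so its rate is first order in substrate for as long as the acid holds still. The acid is the concentration to watch.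

2. Free weak acid has a half-life of 0.17 min against the scavenger, the other concentrations as charged, shorter than the 7.6 min of substrate in the catalysed step. So its making and its loss balance from moment to moment, and with substrate and scavenger at their equal charges I put it at 0.434 mM.

3. Dissociation of that weak acid adds 8.42% of the acid charge, far less than the charge itself, so I see no runaway.

4. Take the acid clock, the rate constant of the catalysed step times the acid charge, 0.0912 min⁻¹: a pseudo-first-order constant. The fraction of substrate left is then the exponential of minus the clock times the time.

5. Over 30 min I commit to 93.5% reacted and a pH of 4.24. Dimerisation runs beside the catalysed step, which leads it by a factor of 1.5 at the start, so I hold my conversion to be low.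

The forecast says 94.9% and pH 4.24, higher in conversion than mine, and on the acid it reads as I do: “The autocatalytic boost is therefore small”.

The simulation gives 95.0% reacted and pH 4.24, and the forecast holds on both.

In this flask the acid clock leaves 6.48% of the substrate, and the reading is 5.0%, with the acid at 102% of its charge. Now take the neighbouring flask with 0.14 mM of acid, everything else as before. Its clock is 0.224 min⁻¹, which over the same time gives 99.9% reacted. The neighbouring flask reads 99.6% reacted, with 0.40% of its substrate left and its acid at 100% of its charge.

Its constants are invented; the flask was simulated.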